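The ten-membered carbocycle is traced back to a cyclohexane. Ring atoms C1–C6 (C4 carrying its methyl) together with C10, its methyl and C9 are the ring and isopropenyl group of carvone; an extra C1–C6 bond therefore hides the cyclodecane in a trans-1-(E-2-silylvinyl)-2-isopropenylcyclohexan-1-ol. One anionic oxy-Cope shift forms C8–C9, breaks C1–C6, fixes C8 and the E-C1=C10 alkene and releases an enolate towards C7 only, which methyl bromoacetate alkylates (C7–C11). The precursor is the fully oxygenated cyclohexanol (C3 dioxolane, C4 and C5 methoxymethyl ethers) reached from (S)-carvone, whose carbonyl carbon becomes C5 so that C6 is simply its α′-carbon.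

Key step: step 13

Remarks before the steps

Assumption: locants are those of the ten-membered ring of the target (C1–C2 oxirane, C3 ketone, C4 carbinol with methyl, C5 and C6 ester carbons, C7 and C8 lactone ring carbons, C9 CH2, C10 CH–CH3, C11(=C13)–C12 lactone). They are kept for the six-membered intermediates, where the isopropenyl carbon is C10 and its CH2 is C9.

Design points:
- The carvone carbonyl carbon is used as C5, which calls for the (S)-enantiomer. C6 is then oxidised by ordinary α′-enolate chemistry, and no γ-enolisation of carvone (prone to aromatisation) is needed.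
- The C4/C5 diol is trans, with O4 cis and O5 trans to isopropenyl. It is made by hydride delivery anti to a trans-oxirane, followed by acid opening of that oxirane at tertiary C4 with inversion.
- After the ring expansion the C1=C10 alkene is saturated before the C–Si bond is oxidised, because the electrophilic oxidation would not spare a trisubstituted alkene.
- The lactone is closed on O8 while C6 is still a ketone, since O6 could otherwise compete.
- The C1=C2 enone is installed kinetically by dehydrogenation, because the conjugated enone is not the thermodynamic isomer in a ten-membered ring.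
- The oxirane of the target is cis, so the Z-enone is the substrate of the epoxidation.
- The C6 configuration of the intermediates up to the cyclohexanone is immaterial (C6 becomes trigonal again) and is drawn as the expected trans isomer.

Step 1
Reactants: 1 (S)-(+)-carvone
Product: 4 6-silyloxycarvone, via silyl dienol ether 2 (not isolated), via silyloxy oxirane 3 (not isolated)
Conditions: TBSOTf, Et3N, CH2Cl2, −78 → 0 °C; pentane, filtration; mCPBA, hexane/CH2Cl2, −20 °C → rt
Reagents that add atoms: tert-butyldimethylsilyl triflate, CC(C)(C)[Si](C)(C)OS(=O)(=O)C(F)(F)F; m-chloroperbenzoic acid, OOC(=O)c1cccc(Cl)c1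
Why: Rubottom oxidation, in which soft enolisation can only remove an α′-proton at C6, mCPBA attacks the electron-rich silyl enol ether much faster than the isopropenyl or the C3=C4 bond and from the face anti to the adjacent C1 isopropenyl group, and the silyloxy oxirane opens with 1,4-silyl shift to the C6 silyl ether (C6–O trans to isopropenyl).

Step 2
Reactants: 4 6-silyloxycarvone
Product: 5 silyloxy epoxy ketone
Conditions: H2O2 (30% aq.), NaOH (cat.), MeOH, 0 °C
Reagents that add atoms: hydrogen peroxide, OO
Why: Weitz–Scheffer nucleophilic epoxidation, in which hydroperoxide adds to C3 axially and anti to the C1 isopropenyl group and the enolate closes on the same face, so that the oxirane is trans to isopropenyl and cis to the C6 silyloxy group while the isopropenyl alkene, inert to a nucleophilic oxidant, survives.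

Step 3
Reactants: 5 silyloxy epoxy ketone
Product: 6 epoxy alcohol
Conditions: NaBH4, CeCl3·7H2O, MeOH, −78 → −40 °C
Reagents that add atoms: none
Why: Luche reduction, in which hydride reaches C5 from the face opposite to both the oxirane oxygen and the bulky C6 silyloxy group (polar Felkin–Anh and steric control agree), which should place the C5 hydroxyl cis to the oxirane and trans to isopropenyl.

Step 4
Reactants: 6 epoxy alcohol
Product: 7 epoxy MOM ether
Conditions: MOMCl, i-Pr2NEt, CH2Cl2, 0 °C → rt
Reagents that add atoms: chloromethyl methyl ether, COCCl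
Why: O-alkylation of the alcohol with the chloromethyl ether (acetal protection) under a weak amine base, which avoids silyl migration from O6 and leaves the oxirane untouched.

Step 5
Reactants: 7 epoxy MOM ether
Product: 8 trans-3,4-diol
Conditions: HClO4 (0.3 M aq.), THF, 0 °C → rt
Reagents that add atoms: water, O
Why: Acid-catalysed epoxide hydrolysis obeying the Fürst–Plattner rule, in which water opens the protonated trisubstituted oxirane at tertiary C4 with inversion, the only trans-diaxial path that keeps isopropenyl equatorial, so that the C4 hydroxyl ends cis to isopropenyl and trans to the C5 MOM-oxy group while C3 keeps its oxygen.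

Step 6
Reactants: 8 trans-3,4-diol
Product: 9 hydroxy ketone
Conditions: SO3·pyridine, DMSO, i-Pr2NEt, CH2Cl2, 0 °C
Reagents that add atoms: none
Why: Parikh–Doering oxidation, in which only the secondary C3 hydroxyl can be oxidised and activated dimethyl sulfoxide neither cleaves the 1,2-diol nor touches the alkene, giving the tertiary α-hydroxy ketone without a new stereocentre.

Step 7
Reactants: 9 hydroxy ketone
Product: 10 bis-MOM ketone
Conditions: MOMCl, i-Pr2NEt, ClCH2CH2Cl, 60 °C
Reagents that add atoms: chloromethyl methyl ether, COCCl
Why: O-alkylation with the chloromethyl ether, in which the tertiary α-ketol hydroxyl, more acidic and less shielded once C3 is trigonal, is capped under forcing but non-enolising amine conditions.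

Step 8
Reactants: 10 bis-MOM ketone
Product: 11 dioxolane silyl ether
Conditions: Me3SiOCH2CH2OSiMe3, TMSOTf (cat.), CH2Cl2, −78 → −20 °C
Reagents that add atoms: 1,2-bis(trimethylsilyloxy)ethane, C[Si](C)(C)OCCO[Si](C)(C)C
Why: Silyl-transfer ketalisation driven by formation of hexamethyldisiloxane, which converts even a hindered α-alkoxy ketone into its dioxolane at low temperature, where the MOM ethers, the silyl ether and the isopropenyl group persist.

Step 9
Reactants: 11 dioxolane silyl ether
Product: 12 C6 alcohol
Conditions: Bu4NF, THF, rt
Reagents that add atoms: none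
Why: Fluoride-induced desilylation (Si–F bond formation) frees the C6 hydroxyl without affecting the acetals or the alkene.

Step 10
Reactants: 12 C6 alcohol
Product: 13 cyclohexanone
Conditions: Dess–Martin periodinane, NaHCO3, CH2Cl2, 0 °C → rt
Reagents that add atoms: none
Why: Dess–Martin oxidation under buffered, non-enolising conditions should give the C6 ketone without epimerising the allylic C1–H next to the new carbonyl.

Step 11
Reactants: 14 ethynyldimethylphenylsilane
Product: 15 (E)-stannylvinylsilane
Conditions: Bu3SnH, AIBN (cat.), neat, 80 °C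
Reagents that add atoms: tributyltin hydride, CCCC[SnH](CCCC)CCCC
Why: Radical hydrostannation, in which the stannyl radical adds to the terminal alkyne carbon and reversible addition equilibrates the product to the E-1,2-dimetallated alkene.

Step 12
Reactants: 13 cyclohexanone; 15 (E)-stannylvinylsilane
Product: 17 trans-dialkenylcyclohexanol, via (E)-silylvinyllithium 16 (not isolated)
Conditions: 15, n-BuLi, THF, −78 °C; then 13, LaCl3·2LiCl, THF, −78 °C; NH4Cl (aq.)
Reagents that add atoms: (E)-stannylvinylsilane 15, CCCC[Sn](CCCC)(CCCC)/C=C/[Si](C)(C)c1ccccc1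
Why: Tin–lithium exchange with retention of alkene geometry followed by 1,2-addition, in which the nucleophile enters C6 equatorially, anti to the adjacent equatorial isopropenyl group and away from the syn-axial C4 MOM-oxy group that blocks the axial path, giving the axial carbinol with trans alkenyl groups while the lanthanum salt suppresses enolisation at C1.

Step 13
Reactants: 17 trans-dialkenylcyclohexanol; 18 methyl bromoacetate
Product: 21 cyclodec-5-enone ester, via potassium alkoxide 19 (not isolated), via potassium enolate 20 (not isolated)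
Conditions: KH, 18-crown-6, THF, 0 °C → rt; then BrCH2CO2Me (excess), −78 °C
Reagents that add atoms: methyl bromoacetate 18, COC(=O)CBr
Why: Deprotonation by KH with 18-crown-6 gives the dissociated C6 alkoxide 19, whose oxyanion weakens the C1–C6 bond and drives a concerted suprafacial [3,3] shift of the array C8=C7–C6–C1–C10=C9, which forms C8–C9, breaks C1–C6 and leaves the E-C1=C10 alkene and the C6=C7 enolate 20, alkylated at C7 by the bromoacetate in an SN2 step. The closest known reaction type is the anionic oxy-Cope ring expansion of trans-1,2-dialkenylcyclohexanols to (E)-cyclodec-5-enones with alkylation of the enolate in the same flask. The ten-membered ring is not closed by a cyclisation but by a four-atom ring expansion: the new C8–C9 bond joins the two alkene termini inside a six-centre chair array while the old six-membered ring is opened. C8 is set by that chair, with both alkenyl groups and the E-silyl group equatorial (chirality transfer from C1 and C6), and C7 by attack of the electrophile on the outer face of the ring enolate, opposite to the C8–C9 bond, which places the acetate arm trans to silicon. The step needs chair rather than boat geometry, secured by the trans-diequatorial alkenyl groups, and a single enolate regioisomer, secured by the rearrangement itself and kept by alkylating at −78 °C with excess electrophile before proton transfer to C5 can occur.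

Step 14
Reactants: 21 cyclodec-5-enone ester
Product: 22 cyclodecanone ester
Conditions: H2 (1 atm), [Ir(cod)(PCy3)(py)]PF6 (5 mol%), CH2Cl2, rt
Reagents that add atoms: none
Why: Homogeneous catalytic hydrogenation, in which the strained E-trisubstituted alkene turns one face to the ring interior, so that syn delivery of hydrogen to the outer face of the conformer inherited from the chair transition state should give the 10S methyl centre while the ketone, ester, acetals and arylsilane are untouched.

Step 15
Reactants: 22 cyclodecanone ester
Product: 24 lactone ketone, via hydroxy ester 23 (not isolated)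
Conditions: KBr, NaOAc, AcOOH, AcOH, 0 °C → rt; then PPTS (cat.), PhH, 50 °C
Reagents that add atoms: peracetic acid, CC(=O)OO
Why: Fleming–Tamao oxidation, in which ipso-bromodesilylation of the phenyl group is followed by peracid-induced 1,2-shift of C8 from silicon to oxygen with retention, and the resulting γ-hydroxy ester lactonises onto O8 without ambiguity because C6 is still a ketone, giving the trans-fused butyrolactone.

Step 16
Reactants: 24 lactone ketone
Product: 25 lactone alcohol
Conditions: LiBH(s-Bu)3, THF, −78 °C; AcOH, −78 °C
Reagents that add atoms: none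
Why: Ketone reduction under Felkin–Anh control, in which the bulky hydride should reach C6 on the outer face of the ring, anti to the C5 MOM-oxy group, to give the 6S alcohol (O5/O6 threo, O6 anti to O8), the lactone being inert at −78 °C and the cold acidic quench preventing acyl transfer to O6.

Step 17
Reactants: 25 lactone alcohol
Product: 26 tris-MOM lactone ketal
Conditions: MOMCl, i-Pr2NEt, CH2Cl2, 40 °C
Reagents that add atoms: chloromethyl methyl ether, COCCl
Why: O-alkylation with the chloromethyl ether under a weak amine base caps O6 before any translactonisation and gives three identical ether groups for a single late release.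

Step 18
Reactants: 26 tris-MOM lactone ketal
Product: 27 keto lactone
Conditions: HCl (1 M aq.), THF, rt
Reagents that add atoms: water, O
Why: Acid-catalysed ketal hydrolysis, in which the dioxolane of a medium-ring ketone (relief of transannular strain on going to the trigonal carbon) is cleaved by dilute acid at room temperature while MOM ethers require much stronger acid.

Step 19
Reactants: 27 keto lactone
Product: 29 (Z)-enone, via trimethylsilyl enol ether 28 (not isolated)
Conditions: TMSOTf, Et3N, CH2Cl2, −20 → 0 °C; then Pd(OAc)2, MeCN, rt
Reagents that add atoms: none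
Why: Saegusa–Ito oxidation, in which soft enolisation can only go towards C2 (C4 is quaternary and the lactone is not enolised), and palladium diacetate converts the silyl enol ether into a palladium enolate whose β-hydride elimination installs the C1=C2 enone kinetically, expected as the cis isomer favoured in a ten-membered ring, without equilibration to the β,γ-isomer.

Step 20
Reactants: 29 (Z)-enone
Product: 30 epoxy ketone
Conditions: t-BuOOH (decane), DBU, CH2Cl2, 0 °C
Reagents that add atoms: tert-butyl hydroperoxide, CC(C)(C)OO
Why: Weitz–Scheffer epoxidation, in which tert-butylperoxide should add to C1 on the exposed face of the twisted enone, anti to the C9 ring bond when C10–H eclipses the alkene (A(1,3) strain with C3), and the enolate closes to the cis-oxirane (1S,2S), the lactone and acetals being inert under non-aqueous conditions.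

Step 21
Reactants: 30 epoxy ketone
Product: 34 methylene lactone, via lithium enolate 31 (not isolated), via Mannich base 32 (not isolated), via ammonium iodide 33 (not isolated)
Conditions: LiN(SiMe3)2, THF, −78 °C; Me2N=CH2+ I−, −78 → 0 °C; then MeI, MeOH, rt; then NaHCO3 (aq.), CH2Cl2, rt
Reagents that add atoms: N,N-dimethylmethyleneiminium iodide, C=[N+](C)C.[I-]
Why: α-Methylenation by Mannich reaction, quaternisation and E1cB elimination, in which the lactone is the only enolisable carbonyl (C3 lies between quaternary C4 and the oxirane CH), the iminium salt traps the enolate at −78 °C and loss of trimethylamine gives the exocyclic alkene.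

Step 22
Reactants: 34 methylene lactone
Product: 35 triol
Conditions: CF3CO2H/CH2Cl2/H2O, 0 °C → rt
Reagents that add atoms: none
Why: Acid-catalysed acetal hydrolysis removes the three MOM groups, and should spare the electron-poor oxirane next to the ketone and the methylene lactone, which tolerate a non-nucleophilic acid at low temperature.

Step 23
Reactants: 35 triol; 36 (E)-crotonic anhydride
Product: 37 CNP0253228.1
Conditions: (E)-crotonic anhydride, pyridine, DMAP (cat.), CH2Cl2, 0 °C → rt
Reagents that add atoms: (E)-crotonic anhydride 36, C/C=C/C(=O)OC(=O)/C=C/C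
Why: DMAP-catalysed acyl transfer esterifies the two secondary hydroxyls at C5 and C6, while the tertiary C4 hydroxyl next to the ketone is too hindered and pyridine (in place of a trialkylamine) avoids deconjugation of the crotonyl group through a ketene.

Compound list

1 | (S)-(+)-carvone, (5S)-2-methyl-5-(prop-1-en-2-yl)cyclohex-2-en-1-one | CC1=CC[C@H](C(C)=C)CC1=O | starting material
2 | silyl dienol ether: tert-butyldimethylsilyl enol ether of 1 (C5–OSi, C5=C6 and C3=C4) | C1=C(O[Si](C)(C)C(C)(C)C)C(C)=CC[C@@H]1C(C)=C | intermediate (not isolated)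
3 | silyloxy oxirane: 5,6-epoxide of 2, oxygen trans to isopropenyl | O1[C@H]2[C@]1(O[Si](C)(C)C(C)(C)C)C(C)=CC[C@@H]2C(C)=C | intermediate (not isolated)
4 | 6-silyloxycarvone: 6-(tert-butyldimethylsilyloxy)carvone, C6–O trans to the C1 isopropenyl | CC(C)(C)[Si](C)(C)O[C@H]1C(=O)C(C)=CC[C@@H]1C(C)=C | intermediate
5 | silyloxy epoxy ketone: 3,4-epoxide of 4, oxirane trans to isopropenyl and cis to O6 | CC(C)(C)[Si](C)(C)O[C@H]1C(=O)[C@@]2(C)O[C@H]2C[C@@H]1C(C)=C | intermediate
6 | epoxy alcohol: C5 carbinol of 5, hydroxyl cis to the oxirane and to O6 | CC(C)(C)[Si](C)(C)O[C@H]1[C@@H](O)[C@@]2(C)O[C@H]2C[C@@H]1C(C)=C | intermediate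
7 | epoxy MOM ether: C5 methoxymethyl ether of 6 | CC(C)(C)[Si](C)(C)O[C@H]1[C@@H](OCOC)[C@@]2(C)O[C@H]2C[C@@H]1C(C)=C | intermediate
8 | trans-3,4-diol: C4–OH cis to isopropenyl (C4 methyl trans), C3–OH trans to C4–OH, C5 OMOM, C6 OTBS | CC(C)(C)[Si](C)(C)O[C@H]1[C@@H](OCOC)[C@](C)(O)[C@@H](O)C[C@@H]1C(C)=C | intermediate
9 | hydroxy ketone: 3-ketone of 8 with free tertiary C4–OH | CC(C)(C)[Si](C)(C)O[C@H]1[C@@H](OCOC)[C@](C)(O)C(=O)C[C@@H]1C(C)=C | intermediate
10 | bis-MOM ketone: C4 and C5 methoxymethyl ethers, C3 ketone, C6 OTBS | CC(C)(C)[Si](C)(C)O[C@H]1[C@@H](OCOC)[C@](C)(OCOC)C(=O)C[C@@H]1C(C)=C | intermediate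
11 | dioxolane silyl ether: C3 ethylene ketal of 10 | CC(C)(C)[Si](C)(C)O[C@H]1[C@@H](OCOC)[C@](C)(OCOC)C2(OCCO2)C[C@@H]1C(C)=C | intermediate
12 | C6 alcohol: desilylated 11 | O[C@H]1[C@@H](OCOC)[C@](C)(OCOC)C2(OCCO2)C[C@@H]1C(C)=C | intermediate
13 | cyclohexanone: C6 ketone with C1 isopropenyl, C3 dioxolane, C4 (methyl, OMOM cis to isopropenyl), C5 OMOM trans to isopropenyl | O=C1[C@@H](OCOC)[C@](C)(OCOC)C2(OCCO2)C[C@@H]1C(C)=C | intermediate
14 | ethynyldimethylphenylsilane | C#C[Si](C)(C)c1ccccc1 | starting material
15 | (E)-stannylvinylsilane: (E)-tributyl[2-(dimethylphenylsilyl)ethenyl]stannane | CCCC[Sn](CCCC)(CCCC)/C=C/[Si](C)(C)c1ccccc1 | intermediate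
16 | (E)-silylvinyllithium: (E)-[2-(dimethylphenylsilyl)ethenyl]lithium | [Li]/C=C/[Si](C)(C)c1ccccc1 | intermediate (not isolated)
17 | trans-dialkenylcyclohexanol: C6 carbinol with E-silylvinyl trans to the C1 isopropenyl, hydroxyl cis to it; C3 dioxolane, C4/C5 OMOM | O[C@]1(/C=C/[Si](C)(C)c2ccccc2)[C@@H](OCOC)[C@](C)(OCOC)C3(OCCO3)C[C@@H]1C(C)=C | intermediate (precursor of the key step)
18 | methyl bromoacetate | COC(=O)CBr | starting material
19 | potassium alkoxide of 17 | [K+].[O-][C@]1(/C=C/[Si](C)(C)c2ccccc2)[C@@H](OCOC)[C@](C)(OCOC)C3(OCCO3)C[C@@H]1C(C)=C | intermediate (not isolated)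
20 | potassium enolate: ten-membered C6=C7 enolate (O cis to C8), E-C1=C10, C8 silyl | [K+].[O-]/C1=C\[C@H]([Si](C)(C)c2ccccc2)C/C(C)=C/CC3(OCCO3)[C@@](C)(OCOC)[C@@H]1OCOC | intermediate (not isolated)
21 | cyclodec-5-enone ester: C6 ketone, C7 CH2CO2Me trans to the C8 SiMe2Ph, E-C1=C10, C3 dioxolane, C4/C5 OMOM | COC(=O)C[C@H]1[C@H]([Si](C)(C)c2ccccc2)C/C(C)=C/CC3(OCCO3)[C@@](C)(OCOC)[C@H](OCOC)C1=O | intermediate (product of the key step)
22 | cyclodecanone ester: 1,10-dihydro-21 with 10S methyl | COC(=O)C[C@H]1[C@H]([Si](C)(C)c2ccccc2)C[C@@H](C)CCC3(OCCO3)[C@@](C)(OCOC)[C@H](OCOC)C1=O | intermediate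
23 | hydroxy ester: C8–OH in place of silicon (retention) | COC(=O)C[C@H]1[C@H](O)C[C@@H](C)CCC2(OCCO2)[C@@](C)(OCOC)[C@H](OCOC)C1=O | intermediate (not isolated)
24 | lactone ketone: trans-fused 12,8-lactone, C6 ketone | C1C(=O)O[C@@H]2C[C@@H](C)CCC3(OCCO3)[C@@](C)(OCOC)[C@H](OCOC)C(=O)[C@@H]12 | intermediate
25 | lactone alcohol: 6S carbinol of 24 | C1C(=O)O[C@@H]2C[C@@H](C)CCC3(OCCO3)[C@@](C)(OCOC)[C@H](OCOC)[C@@H](O)[C@@H]12 | intermediate
26 | tris-MOM lactone ketal: C4, C5, C6 OMOM, C3 dioxolane | C1C(=O)O[C@@H]2C[C@@H](C)CCC3(OCCO3)[C@@](C)(OCOC)[C@H](OCOC)[C@@H](OCOC)[C@@H]12 | intermediate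
27 | keto lactone: C3 ketone of 26 | C1C(=O)O[C@@H]2C[C@@H](C)CCC(=O)[C@@](C)(OCOC)[C@H](OCOC)[C@@H](OCOC)[C@@H]12 | intermediate
28 | trimethylsilyl enol ether: C2=C3 enol ether of 27 (alkene geometry not defined) | C1C(=O)O[C@@H]2C[C@@H](C)CC=C(O[Si](C)(C)C)[C@@](C)(OCOC)[C@H](OCOC)[C@@H](OCOC)[C@@H]12 | intermediate (not isolated)
29 | (Z)-enone: C1=C2 cis-enone conjugated to the C3 ketone | C1C(=O)O[C@@H]2C[C@@H](C)/C=C\C(=O)[C@@](C)(OCOC)[C@H](OCOC)[C@@H](OCOC)[C@@H]12 | intermediate
30 | epoxy ketone: (1S,2S) cis-oxirane next to the C3 ketone | C1C(=O)O[C@@H]2C[C@@H](C)[C@@H]3O[C@@H]3C(=O)[C@@](C)(OCOC)[C@H](OCOC)[C@@H](OCOC)[C@@H]12 | intermediate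
31 | lithium enolate of lactone 30 | C1=C([O-])O[C@@H]2C[C@@H](C)[C@@H]3O[C@@H]3C(=O)[C@@](C)(OCOC)[C@H](OCOC)[C@@H](OCOC)[C@@H]12.[Li+] | intermediate (not isolated)
32 | Mannich base: C11 dimethylaminomethyl lactone (C11 configuration not defined) | CN(C)CC1C(=O)O[C@@H]2C[C@@H](C)[C@@H]3O[C@@H]3C(=O)[C@@](C)(OCOC)[C@H](OCOC)[C@@H](OCOC)[C@@H]12 | intermediate (not isolated)
33 | ammonium iodide: trimethylammonium salt of 32 | C[N+](C)(C)CC1C(=O)O[C@@H]2C[C@@H](C)[C@@H]3O[C@@H]3C(=O)[C@@](C)(OCOC)[C@H](OCOC)[C@@H](OCOC)[C@@H]12.[I-] | intermediate (not isolated)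
34 | methylene lactone: α-methylene lactone with C4, C5, C6 OMOM | C=C1C(=O)O[C@@H]2C[C@@H](C)[C@@H]3O[C@@H]3C(=O)[C@@](C)(OCOC)[C@H](OCOC)[C@@H](OCOC)[C@@H]12 | intermediate
35 | triol: 4,5,6-trihydroxy epoxy keto methylene lactone | C=C1C(=O)O[C@@H]2C[C@@H](C)[C@@H]3O[C@@H]3C(=O)[C@@](C)(O)[C@H](O)[C@@H](O)[C@@H]12 | intermediate
36 | (E)-crotonic anhydride, (E)-but-2-enoic anhydride | C/C=C/C(=O)OC(=O)/C=C/C | starting material
37 | CNP0253228.1: (1S,2S,4S,5R,6S,7S,8R,10R)-5,6-bis[(E)-but-2-enoyloxy]-1,2-epoxy-4-hydroxy-3-oxo ten-membered 12,8-lactone with C11=C13 methylene | C=C1C(=O)O[C@@H]2C[C@@H](C)[C@@H]3O[C@@H]3C(=O)[C@@](C)(O)[C@H](OC(=O)/C=C/C)[C@@H](OC(=O)/C=C/C)[C@@H]12 | target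

Total step count: 23. Longest linear sequence: 22 steps (steps 1–10 and 12–23 from (S)-carvone); step 11 prepares the vinylstannane.

Steps most likely to fail

Step 13 (key step). The rearrangement may be followed by proton transfer between the potassium enolate and the alkylated ketone. That would lead to over-alkylation, or to migration of the enolate to C5 with β-elimination of the C4 MOM-oxy group; O-alkylation is also possible under crown-ether conditions. Fallback: setting out from 17, the rearrangement is run alone and enolate 20 is quenched with Me3SiCl to give the ten-membered trimethylsilyl enol ether F1. This is cleaved with MeLi (THF, 0 °C) to the salt-free lithium enolate F2, which is less basic and regiostable, and F2 is alkylated with 18 in THF/DMPU at −78 °C. The route is rejoined at 21.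

Step 14. The E-alkene can swing through the ring and expose either face, and the alkene may migrate before hydrogen is delivered; either process erodes the C10 configuration. Fallback: setting out from 21, substrate control is replaced by catalyst control. The alkene is hydrogenated with a cationic iridium complex of a chiral phosphinooxazoline, [Ir(cod)(L)]B[3,5-(CF3)2C6H3]4 with L = (S)- or (R)-2-[2-(diphenylphosphino)phenyl]-4-tert-butyl-4,5-dihydrooxazole, under H2 (50 bar) in CH2Cl2. The antipode that matches the substrate is chosen, and the route is rejoined at 22 with no new compound (F0).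

Step 20. Peroxide may add to the wrong face of the enone, bond rotation in the peroxy enolate may give the trans-oxirane, or base may deconjugate the enone through C10–H. Fallback: setting out from 29, the ketone is reduced with NaBH4/CeCl3·7H2O (MeOH, −78 °C) to the Z-allylic alcohol F3, whose hydroxyl lies on the face that is to carry the oxirane (the epimer can be re-oxidised to 29 and recycled). Hydroxyl-directed, stereospecific epoxidation with VO(acac)2 and t-BuOOH (CH2Cl2, 0 °C) then gives the syn epoxy alcohol F4, which Dess–Martin periodinane oxidises to 30.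

Further compounds
F1 | step 13 | trimethylsilyl enol ether of the ring-expanded ketone (C6=C7, E-C1=C10, C8 silyl) | C[Si](C)(C)O/C1=C\[C@H]([Si](C)(C)c2ccccc2)C/C(C)=C/CC3(OCCO3)[C@@](C)(OCOC)[C@@H]1OCOC
F2 | step 13 | lithium enolate of the ring-expanded ketone | [Li+].[O-]/C1=C\[C@H]([Si](C)(C)c2ccccc2)C/C(C)=C/CC3(OCCO3)[C@@](C)(OCOC)[C@@H]1OCOC
F0 | step 14 | none | none
F3 | step 20 | Z-allylic alcohol (C3 carbinol of 29, hydroxyl syn to the future oxirane) | C1C(=O)O[C@@H]2C[C@@H](C)/C=C\[C@H](O)[C@@](C)(OCOC)[C@H](OCOC)[C@@H](OCOC)[C@@H]12
F4 | step 20 | syn epoxy alcohol (cis-oxirane, C3 carbinol) | C1C(=O)O[C@@H]2C[C@@H](C)[C@@H]3O[C@@H]3[C@H](O)[C@@](C)(OCOC)[C@H](OCOC)[C@@H](OCOC)[C@@H]12
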